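What excess of left-handed product did the flask hold at the two asked times, and how much substrate had reacted?

| setting | cedar | ash | flask |
|---|---|---|---|
| left-handed substrate | 0.80 M | 0.80 M | 0.80 M |
| right-handed substrate | 0.80 M | 0.80 M | 0.80 M |
| reagent | 0.80 equiv | 0.80 equiv | 0.800 equiv |
| free catalyst | 21 mol% | 33 mol% | 15 mol% |
| remark | run made earlier | run made earlier |  |
| time |  |  | 20 min |

- cedar (time / min: left-handed product / %, right-handed product / %, left-handed substrate / %): 2.00: 7.5, 2.9, 41.3; 4.00: 9.8, 3.2, 38.8; 10.0: 11.3, 5.9, 34.0; 25.0: 9.6, 10.6, 32.7
- ash (time / min: left-handed product / %, right-handed product / %, left-handed substrate / %): 3.00: 13.9, 1.8, 36.9; 8.00: 12.8, 7.3, 30.2; 15.0: 13.3, 9.5, 31.6; 25.0: 13.7, 11.7, 29.1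

(readings scatter by 1 percentage point)

- excess of left-handed product over right-handed product in the product at 25 s
- excess of left-handed product over right-handed product in the product at 20 min
- part of the left-handed substrate and right-handed substrate charged together that has reacted at 20 min

- free catalyst is single-handed; left-handed substrate and right-handed substrate are mirror images of each other, charged as a racemate, each of them at the stated concentration
- steps under discussion: reagent + free catalyst + left-handed substrate -> free catalyst + left-handed product; reagent + free catalyst + right-handed substrate -> free catalyst + right-handed product; free catalyst -> spent catalyst; 2 reagent -> homo dimer; left-handed product <-> right-handed product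
- an excess is the difference of the two amounts in percent of their sum
- an excess is below zero if the other one leads

The excess falls with time in both earlier runs, so I read it as a clock, but a noisy one. I used ash, whose product at 25.0 min stood higher than cedar's. There the excess went from 77.1% at 3.00 min to 7.87% at 25.0 min, though the later figure rests on a difference of 2 percentage points against a scatter of 1 point. That gave a reading of 6.68 min for the excess half-life, the time in which the excess of the product standing in the flask halves, late-formed product counted. The racemisation step, left-handed product <-> right-handed product, holds no catalyst, so I carried this reading to the flask, assuming its product was made about as early as in ash. From the ash excess at 3.00 min I then reckoned 13.2% for the flask at 20 min.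

The forecast gave 74%, 13% and 15.5%, saying of the end: “Late-formed product is fresher, which leaves about 13%”.

The flask gave 74.1%, 11.8% and 16.4%, so the forecast stood within its margins.

    reagent + free catalyst + left-handed substrate → free catalyst + left-handed product (k = 1.37 M⁻² min⁻¹)
    reagent + free catalyst + right-handed substrate → free catalyst + right-handed product (k = 0.182 M⁻² min⁻¹)
    free catalyst → spent catalyst (k = 0.0267 min⁻¹)
    2 reagent → homo dimer (k = 0.310 M⁻¹ min⁻¹)
    left-handed product ⇌ right-handed product (k = 0.0634 min⁻¹)

My reckoning from the ash excess contains no catalyst loading, so it gives the same 13.2% for the neighbouring flask with 9 mol% of free catalyst, which held 13.2%, while the flask held 11.8%. In the flask, half of the turnover to left-handed product was done by 2.42 min, and the relaxation half-life of left-handed product and right-handed product by their step alone, 5.47 min, is shorter than the 17.6 min from then to the asked time; over that span this step alone leaves 10.8% of the excess, which turns 74.1% into 8.00%, less than the 11.8% found.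

The numbers in the tables were generated by integration from invented constants, and the scatter is random.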